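Ring B is disconnected at its two vicinal C–O bonds: the bridging oxygen on C1' and the hydroxyl on C2' lie directly beside C6'–Br, with the second bromine at C4', exactly the pattern that results when O2 is added across C4–C5 of 1,3-dibromobenzene. One enzymatic cis-dioxygenation of this bought arene, which needs no preparation, therefore installs both oxygens and leaves two distinguishable carbinols. The one beside C–H is silylated; oxidation of the other re-aromatises the ring to a monoprotected catechol, whose free oxygen is arylated with ring A from an aryl(trimethoxyphenyl)iodonium salt made from 2,4-dibromo-6-methoxyaniline. Desilylation gives the target.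

Key step: step 1

Remark: the (1S,2S) configuration of diol 2 is assigned by analogy with the cis-diols this enzyme gives with other halobenzenes; the target has no stereocentre and both centres of 2 are erased in step 3, so the route does not depend on this assignment.

Remark: ring B is re-aromatised directly after the two oxygens have been told apart, so that the diaryl ether is made on a phenoxide and not on an alkoxide of the acid- and base-sensitive diene.

Step 1
Reactants: 1 1,3-dibromobenzene
Product: 2 (1S,2S)-3,5-dibromocyclohexa-3,5-diene-1,2-diol
Conditions: recombinant E. coli whole cells expressing toluene dioxygenase (todC1C2BA, IPTG-induced, no diol dehydrogenase), air, glucose, phosphate buffer pH 7.2, 30 °C; EtOAc extraction at pH 7–8, no acid contact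
Reagents that add atoms: dioxygen, O=O
Why: This is an arene cis-dihydroxylation by a ring-hydroxylating non-haem iron dioxygenase: NADH-derived electrons reach the mononuclear iron centre (divalent iron) through the reductase, ferredoxin and iron–sulfur components, O2 is bound and activated there, and both oxygen atoms are delivered to the same face of one C=C of the arene held above the metal. The closest known reaction type is the whole-cell toluene dioxygenase oxidation of bromobenzene and other halobenzenes to cis-cyclohexadienediols, the host lacking the dehydrogenase that would carry the diol on to a catechol. No ring is closed; two C–O bonds are formed. The two stereocentres (C1 and C2 of 2) arise together by suprafacial delivery of both oxygens, so they are necessarily cis, and the face is chosen by the active site (catalyst control), drawn here as (1S,2S). The only selectivity needed is attack on an unsubstituted C–H/C–H bond and not on a brominated carbon, and the substrate secures the constitution by itself: its only two such bonds, C4–C5 and C5–C6, are mirror images of each other, so either gives the 3,5-dibromo-1,2-diol with one carbinol beside C–Br and one beside C–H. Which of the two is oxidised fixes only the absolute configuration, which is immaterial because both centres are erased when ring B is re-aromatised.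

Step 2
Reactants: 2 (1S,2S)-3,5-dibromocyclohexa-3,5-diene-1,2-diol
Product: 3 (1S,6S)-2,4-dibromo-6-[(triisopropylsilyl)oxy]cyclohexa-2,4-dien-1-ol
Conditions: TIPSCl (1.05 equiv), imidazole, cat. DMAP, DMF, 0 °C to rt
Reagents that add atoms: chlorotriisopropylsilane (TIPSCl), CC(C)[Si](Cl)(C(C)C)C(C)C
Why: Imidazole-promoted silyl ether formation is sterically governed, so the bulky silyl group should go to the C1 hydroxyl of 2 (flanked by the vinylic C6–H) and not to the C2 hydroxyl, which is shielded and inductively deactivated by the neighbouring C3–Br; the medium stays basic, so the diene is not exposed to acid, and no stereocentre is formed or touched.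

Step 3
Reactants: 3 (1S,6S)-2,4-dibromo-6-[(triisopropylsilyl)oxy]cyclohexa-2,4-dien-1-ol
Product: 5 2,4-dibromo-6-[(triisopropylsilyl)oxy]phenol, via dienone 4 (not isolated)
Conditions: Dess–Martin periodinane (1.1 equiv), NaHCO3, CH2Cl2, 0 °C; aq. Na2S2O3/NaHCO3 work-up
Reagents that add atoms: none
Why: Dess–Martin oxidation of the remaining allylic carbinol gives dienone 4, whose C6–H (alpha to the carbonyl, on the silyloxy-bearing carbon) is lost by keto–enol tautomerisation, so the ring aromatises to the phenol and both stereocentres disappear; NaHCO3 keeps the medium from turning acidic, which would dehydrate the diene.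

Step 4
Reactants: 6 2,4-dibromo-6-methoxyaniline
Product: 8 1,5-dibromo-2-iodo-3-methoxybenzene, via diazonium tosylate 7 (not isolated)
Conditions: p-TsOH·H2O, NaNO2, KI, MeCN/H2O, 10 °C to rt
Reagents that add atoms: potassium iodide, [K+].[I-]
Why: In this Sandmeyer-type iodination the weakly basic aniline is diazotised by NaNO2 and a sulfonic acid to a tolerably stable arenediazonium tosylate, which iodide reduces and captures as the aryl iodide without a copper salt, the aryl bromides and the methyl ether being inert.

Step 5
Reactants: 8 1,5-dibromo-2-iodo-3-methoxybenzene
Product: 10 (2,4-dibromo-6-methoxyphenyl)(2,4,6-trimethoxyphenyl)iodonium 4-methylbenzenesulfonate, via hydroxy(tosyloxy)iodoarene 9 (not isolated)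
Conditions: mCPBA, p-TsOH·H2O, MeCN, 60 °C; then 1,3,5-trimethoxybenzene, rt; precipitation from Et2O
Reagents that add atoms: 1,3,5-trimethoxybenzene, COc1cc(OC)cc(OC)c1; p-toluenesulfonic acid, Cc1ccc(cc1)S(=O)(=O)O
Why: In this one-pot diaryliodonium synthesis the peracid oxidises the aryl iodide to a trivalent-iodine hydroxy tosylate, which attacks the very electron-rich 1,3,5-trimethoxybenzene (three equivalent free positions) in an electrophilic aromatic substitution, the trimethoxyphenyl group being chosen as the ligand that is not transferred later.

Step 6
Reactants: 5 2,4-dibromo-6-[(triisopropylsilyl)oxy]phenol; 10 (2,4-dibromo-6-methoxyphenyl)(2,4,6-trimethoxyphenyl)iodonium 4-methylbenzenesulfonate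
Product: 11 [3,5-dibromo-2-(2,4-dibromo-6-methoxyphenoxy)phenoxy]triisopropylsilane
Conditions: 5 and 10 (1.1 equiv) in THF, KOtBu (1.05 equiv) added at 0 °C, then 40 °C
Reagents that add atoms: none
Why: Metal-free O-arylation of a phenoxide with a diaryliodonium salt (ligand exchange at trivalent iodine, then ligand coupling) tolerates ortho substituents on both partners and leaves aryl bromides untouched; the electron-poorer dibromomethoxyphenyl group should be transferred in preference to the electron-rich trimethoxyphenyl ligand, and the oxygen flanked by bromine should be the one that couples, because the bulky silyl group is better accommodated on the oxygen next to C–H and the phenoxide ortho and para to bromine is the more stabilised one.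

Step 7
Reactants: 11 [3,5-dibromo-2-(2,4-dibromo-6-methoxyphenoxy)phenoxy]triisopropylsilane
Product: 12 3,5-dibromo-2-(2,4-dibromo-6-methoxyphenoxy)phenol
Conditions: TBAF (1.1 equiv), AcOH (1.1 equiv), THF, 0 °C to rt
Reagents that add atoms: none
Why: Fluoride-induced cleavage of the aryl silyl ether, buffered with acetic acid, should free the phenol without touching the diaryl ether, the methyl ether or the aryl bromides, and gives the target, which has no stereocentre.

Compound list
1 | 1,3-dibromobenzene | Brc1cccc(Br)c1 | starting material
2 | (1S,2S)-3,5-dibromocyclohexa-3,5-diene-1,2-diol | O[C@H]1C=C(Br)C=C(Br)[C@H]1O | intermediate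
3 | (1S,6S)-2,4-dibromo-6-[(triisopropylsilyl)oxy]cyclohexa-2,4-dien-1-ol | CC(C)[Si](C(C)C)(C(C)C)O[C@H]1C=C(Br)C=C(Br)[C@H]1O | intermediate
4 | (6S)-2,4-dibromo-6-[(triisopropylsilyl)oxy]cyclohexa-2,4-dien-1-one | CC(C)[Si](C(C)C)(C(C)C)O[C@H]1C=C(Br)C=C(Br)C1=O | intermediate
5 | 2,4-dibromo-6-[(triisopropylsilyl)oxy]phenol | CC(C)[Si](C(C)C)(C(C)C)Oc1cc(Br)cc(Br)c1O | intermediate
6 | 2,4-dibromo-6-methoxyaniline | COc1cc(Br)cc(Br)c1N | starting material
7 | 2,4-dibromo-6-methoxybenzenediazonium 4-methylbenzenesulfonate | COc1cc(Br)cc(Br)c1[N+]#N.Cc1ccc(cc1)S(=O)(=O)[O-] | intermediate
8 | 1,5-dibromo-2-iodo-3-methoxybenzene | COc1cc(Br)cc(Br)c1I | intermediate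
9 | 1,5-dibromo-2-[hydroxy(tosyloxy)-λ3-iodanyl]-3-methoxybenzene | COc1cc(Br)cc(Br)c1I(O)OS(=O)(=O)c1ccc(C)cc1 | intermediate
10 | (2,4-dibromo-6-methoxyphenyl)(2,4,6-trimethoxyphenyl)iodonium 4-methylbenzenesulfonate | COc1cc(OC)c([I+]c2c(OC)cc(Br)cc2Br)c(OC)c1.Cc1ccc(cc1)S(=O)(=O)[O-] | intermediate
11 | [3,5-dibromo-2-(2,4-dibromo-6-methoxyphenoxy)phenoxy]triisopropylsilane | COc1cc(Br)cc(Br)c1Oc1c(O[Si](C(C)C)(C(C)C)C(C)C)cc(Br)cc1Br | intermediate
12 | 3,5-dibromo-2-(2,4-dibromo-6-methoxyphenoxy)phenol | COc1cc(Br)cc(Br)c1Oc1c(O)cc(Br)cc1Br | target

Total step count: 7
Longest linear sequence: 5 steps (steps 1, 2, 3, 6 and 7, from 1 to 12); steps 4 and 5 build the ring A reagent in parallel.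

Steps most likely to fail

Step 6 (diaryl ether formation). Under base the silyl group may shuttle between the two ortho oxygens of ring B, so that part of the material couples through the oxygen flanked by C–H. Ligand coupling may also stall because four ortho substituents, one of them a bulky silyloxy group, crowd the new C–O bond. The fallback replaces the silyl ether by a small acetal that cannot migrate. It sets out from 2: MOMCl and i-Pr2NEt in CH2Cl2 at 0 °C should alkylate mainly the hydroxyl beside C–H to give (1S,6S)-2,4-dibromo-6-(methoxymethoxy)cyclohexa-2,4-dien-1-ol F1, any regioisomer being removed by chromatography at this early stage. Buffered Dess–Martin oxidation should then give, by way of (6S)-2,4-dibromo-6-(methoxymethoxy)cyclohexa-2,4-dien-1-one F2, the aromatised 2,4-dibromo-6-(methoxymethoxy)phenol F3. Coupling with 10 under the conditions of step 6 should give 1,5-dibromo-2-(2,4-dibromo-6-methoxyphenoxy)-3-(methoxymethoxy)benzene F4, and HCl in MeOH at 40 °C removes the acetal, so the fallback comes back to the route at 12.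

Step 1 (biocatalytic dioxygenation). The lipophilic dihalide may be turned over slowly or poison the cells, and the diol may be lost by dehydration during isolation. The fallback changes the biocatalyst and the process, not only the medium: 1 is offered to a ring-hydroxylating dioxygenase of the chlorobenzene-degrading type (a homologous multicomponent iron enzyme evolved for polyhalogenated benzenes) expressed in the same dehydrogenase-free host. The substrate is fed from a second liquid phase (liquid paraffin) that keeps its aqueous concentration low. This sets out from 1 and comes back at 2 (no new compound, F0).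

Step 3 (oxidation and aromatisation). The diene may lose water or silanol under traces of acid before it is oxidised, which gives bromophenol derivatives with one oxygen too few, and excess periodinane may oxidise phenol 5 further. The fallback inverts the order of oxidation and protection and does the oxidation enzymatically at neutral pH. Setting out from 2, resting cells expressing the NAD+-dependent toluene cis-dihydrodiol dehydrogenase should dehydrogenate the diol to 3,5-dibromobenzene-1,2-diol F5. One equivalent of TIPSCl with imidazole in DMF should then silylate the hydroxyl beside C–H, which is the more accessible position and also the one favoured when the silyl group equilibrates, and the fallback comes back at 5.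

Further compounds
F1 | step 6 | (1S,6S)-2,4-dibromo-6-(methoxymethoxy)cyclohexa-2,4-dien-1-ol | COCO[C@H]1C=C(Br)C=C(Br)[C@H]1O
F2 | step 6 | (6S)-2,4-dibromo-6-(methoxymethoxy)cyclohexa-2,4-dien-1-one | COCO[C@H]1C=C(Br)C=C(Br)C1=O
F3 | step 6 | 2,4-dibromo-6-(methoxymethoxy)phenol | COCOc1cc(Br)cc(Br)c1O
F4 | step 6 | 1,5-dibromo-2-(2,4-dibromo-6-methoxyphenoxy)-3-(methoxymethoxy)benzene | COCOc1cc(Br)cc(Br)c1Oc1c(OC)cc(Br)cc1Br
F0 | step 1 | none | none
F5 | step 3 | 3,5-dibromobenzene-1,2-diol | Oc1cc(Br)cc(Br)c1O
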